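**Retrosynthetic overview**

1. Forward order: 1 + 2 + 3 → 4 → 5 → 6 → 7 → 8 (4 and 5 are not isolated); three steps.
2. 8 ⇒ 7: C3 and C4 are set together by one cis-hydrogenation of the tetrasubstituted ring alkene on the face away from the C2 aryl group, which gives the all-cis oxolane.
3. 7 ⇒ 6: 1,2-reduction of the ring enal.
4. 6 ⇒ 1 + 2 + 3: key bond O1–C2, an amine-catalysed enantioselective oxa-Michael addition that sets the only catalyst-controlled stereocentre; in the same flask C3–C4 closes onto the alkyne and the aryl group of 3 caps the exocyclic carbon.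
5. Rings: the single oxolane ring is made in step 1 (as a 2,5-dihydrofuran) and saturated in step 3.

Assumption: 1 and 3 are bought as catalogue chemicals; 2 is a bulk chemical.

**Step 1**
Reactants: 1 (2E)-3-(3,4,5-trimethoxyphenyl)prop-2-enal; 2 prop-2-yn-1-ol; 3 1-iodo-2,4,5-trimethoxybenzene
Product: 6 (2S)-4-[(2,4,5-trimethoxyphenyl)methyl]-2-(3,4,5-trimethoxyphenyl)-2,5-dihydrofuran-3-carbaldehyde, via oxa-Michael adduct 4 (not isolated), via exocyclic arylidene aldehyde 5 (not isolated)
Conditions: 2 (3 equiv), 3 (1.3 equiv), (R)-2-[diphenyl(trimethylsilyloxy)methyl]pyrrolidine (20 mol %), Pd2(dba)3 (2.5 mol %), P(2-furyl)3 (10 mol %), NaOAc (1.5 equiv), THF–DMSO 4:1, 30 °C, argon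
Reagents that add atoms: none
Why: Proposed new method: the (R)-amine converts 1 into its iminium ion, 2 adds reversibly to the unshielded face of the β-carbon (oxa-Michael; this C–O bond sets C2, S in 6), the enamine so formed attacks anti and 5-exo-dig the terminal alkyne bound to the aryl–palladium iodide that 3 forms with zerovalent palladium, reductive elimination places the aryl group on the exocyclic carbon (5), and the β,γ-unsaturated iminium ion relaxes through its dienamine to the conjugated ring enal, after which C2 can no longer erode by retro-oxa-Michael; the closest known reaction types are the amine/PdCl2 co-catalysed dynamic kinetic oxa-Michael–carbocyclisation of propargyl alcohol with enals (proton instead of aryl) and the racemic three-component coupling of propargyl alkoxides, alkylidene malonates and aryl iodides under zerovalent palladium (same anti attack on an aryl–palladium-activated alkyne).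

**Step 2**
Reactants: 6 (2S)-4-[(2,4,5-trimethoxyphenyl)methyl]-2-(3,4,5-trimethoxyphenyl)-2,5-dihydrofuran-3-carbaldehyde
Product: 7 [(2S)-4-[(2,4,5-trimethoxyphenyl)methyl]-2-(3,4,5-trimethoxyphenyl)-2,5-dihydrofuran-3-yl]methanol
Conditions: NaBH4, CeCl3·7H2O, MeOH, −20 to 0 °C, argon
Reagents that add atoms: none
Why: Luche reduction: the cerium-activated borohydride adds only 1,2 to the aldehyde, so the tetrasubstituted alkene and the C2 stereocentre are untouched.

**Step 3**
Reactants: 7 [(2S)-4-[(2,4,5-trimethoxyphenyl)methyl]-2-(3,4,5-trimethoxyphenyl)-2,5-dihydrofuran-3-yl]methanol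
Product: 8 [(2R,3R,4R)-4-[(2,4,5-trimethoxyphenyl)methyl]-2-(3,4,5-trimethoxyphenyl)oxolan-3-yl]methanol
Conditions: H2 (10 bar), [Ir(cod)(PCy3)(py)]PF6 (5 mol %), CH2Cl2, 0 to 25 °C
Reagents that add atoms: none
Why: Hydroxyl-directed homogeneous hydrogenation of a tetrasubstituted alkene: the CH2OH group on the alkene carbon holds the cationic iridium hydride, which can reach only the ring face opposite the C2 aryl group, so both hydrogens enter cis on that face and C3 (R) and C4 (R) end up cis to the aryl group and to each other, without hydrogenolysis of the benzylic C2–O bond.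

**Compound list**

1 | (2E)-3-(3,4,5-trimethoxyphenyl)prop-2-enal | COc1cc(/C=C/C=O)cc(OC)c1OC | starting material
2 | prop-2-yn-1-ol | C#CCO | starting material
3 | 1-iodo-2,4,5-trimethoxybenzene | COc1cc(OC)c(OC)cc1I | starting material
4 | (3R)-3-(prop-2-yn-1-yloxy)-3-(3,4,5-trimethoxyphenyl)propanal (oxa-Michael adduct; reacts on as its enamine with the amine catalyst) | C#CCO[C@H](CC=O)c1cc(OC)c(OC)c(OC)c1 | intermediate
5 | (2R,3R,4Z)-4-[(2,4,5-trimethoxyphenyl)methylidene]-2-(3,4,5-trimethoxyphenyl)oxolane-3-carbaldehyde (2,3-trans; C3 is erased when the alkene moves into the ring) | O=C[C@H]1[C@H](c2cc(OC)c(OC)c(OC)c2)OC/C1=C\c3cc(OC)c(OC)cc3OC | intermediate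
6 | (2S)-4-[(2,4,5-trimethoxyphenyl)methyl]-2-(3,4,5-trimethoxyphenyl)-2,5-dihydrofuran-3-carbaldehyde | COc1cc(OC)c(OC)cc1CC1=C(C=O)[C@H](c2cc(OC)c(OC)c(OC)c2)OC1 | intermediate
7 | [(2S)-4-[(2,4,5-trimethoxyphenyl)methyl]-2-(3,4,5-trimethoxyphenyl)-2,5-dihydrofuran-3-yl]methanol | COc1cc(OC)c(OC)cc1CC1=C(CO)[C@H](c2cc(OC)c(OC)c(OC)c2)OC1 | intermediate
8 | [(2R,3R,4R)-4-[(2,4,5-trimethoxyphenyl)methyl]-2-(3,4,5-trimethoxyphenyl)oxolan-3-yl]methanol (all-cis) | COc1cc(OC)c(OC)cc1C[C@H]1CO[C@@H](c2cc(OC)c(OC)c(OC)c2)[C@H]1CO | target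

The descriptor at C2 changes from S (6, 7) to R (8) only because the priority of C3 falls when it becomes sp3; the spatial arrangement at C2 is the same.

**Step count and risks**

Total steps: 3. Longest linear sequence: 3.

The three steps most likely to fail are steps 1, 2 and 3, in that order of concern for 1 and 3.

Step 1 is the new cascade and the weakest point. Possible failures are copper-free alkynylation of 3 by 2, protonation of the vinyl–palladium species instead of arylation, or low enantioselectivity. The fallback uses known chemistry, sets out from 2 and 3 and comes back to the route at 7. Knoevenagel condensation of purchased 3,4,5-trimethoxybenzaldehyde with diethyl malonate (piperidine, AcOH, toluene, reflux) gives diethyl 2-[(3,4,5-trimethoxyphenyl)methylidene]propanedioate F1. The known racemic three-component coupling of the potassium alkoxide of 2 (KOtBu) with F1 and 3 under Pd(PPh3)4 in DMSO–THF gives racemic diethyl (4Z)-4-[(2,4,5-trimethoxyphenyl)methylidene]-2-(3,4,5-trimethoxyphenyl)oxolane-3,3-dicarboxylate F2. Krapcho dealkoxycarbonylation (LiCl, wet DMSO, 150 °C), followed by DBU to move the alkene into conjugation, gives racemic ethyl 4-[(2,4,5-trimethoxyphenyl)methyl]-2-(3,4,5-trimethoxyphenyl)-2,5-dihydrofuran-3-carboxylate F3. Reduction with i-Bu2AlH (CH2Cl2, −78 °C) gives racemic [4-[(2,4,5-trimethoxyphenyl)methyl]-2-(3,4,5-trimethoxyphenyl)-2,5-dihydrofuran-3-yl]methanol F4. Preparative chromatography on a chiral phase then separates 7 from its enantiomer [(2R)-4-[(2,4,5-trimethoxyphenyl)methyl]-2-(3,4,5-trimethoxyphenyl)-2,5-dihydrofuran-3-yl]methanol F5, which is set aside.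

Step 2 could fail through 1,4-reduction, or because 6 or 7 oxidises to the furan or ionises at the doubly activated C2–O bond on handling. The fallback avoids the allylic alcohol altogether, sets out from 6 and comes back at 8. Pinnick oxidation (NaClO2, NaH2PO4, 2-methylbut-2-ene, t-BuOH–H2O) gives (2S)-4-[(2,4,5-trimethoxyphenyl)methyl]-2-(3,4,5-trimethoxyphenyl)-2,5-dihydrofuran-3-carboxylic acid F6. Carboxylate-directed hydrogenation with Ru(OAc)2(BINAP), as whichever enantiomer matches the substrate bias (H2 80 bar, MeOH), gives the all-cis acid (2R,3S,4R)-4-[(2,4,5-trimethoxyphenyl)methyl]-2-(3,4,5-trimethoxyphenyl)oxolane-3-carboxylic acid F7. Reduction with LiAlH4 (THF, 0 °C) gives 8.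

Step 3 could fail because the hindered tetrasubstituted alkene reacts slowly or migrates under iridium hydride, or because face selectivity is incomplete. The fallback replaces hydroxyl-directed homogeneous delivery by purely steric control on a metal surface with the hydroxyl masked; it sets out from 7 and comes back at 8. Silylation (TBSCl, imidazole, DMF) gives tert-butyl{[(2S)-4-[(2,4,5-trimethoxyphenyl)methyl]-2-(3,4,5-trimethoxyphenyl)-2,5-dihydrofuran-3-yl]methoxy}dimethylsilane F8. Hydrogenation over 5 % Rh/Al2O3 (H2 60 bar, EtOAc), which adsorbs the alkene on the face away from the aryl group and spares the benzylic ether, gives tert-butyl{[(2R,3R,4R)-4-[(2,4,5-trimethoxyphenyl)methyl]-2-(3,4,5-trimethoxyphenyl)oxolan-3-yl]methoxy}dimethylsilane F9. Bu4NF (THF) then gives 8.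

**Further compounds**

F1 | step 1 | diethyl 2-[(3,4,5-trimethoxyphenyl)methylidene]propanedioate | CCOC(=O)C(=Cc1cc(OC)c(OC)c(OC)c1)C(=O)OCC
F2 | step 1 | racemic diethyl (4Z)-4-[(2,4,5-trimethoxyphenyl)methylidene]-2-(3,4,5-trimethoxyphenyl)oxolane-3,3-dicarboxylate | CCOC(=O)C1(C(=O)OCC)C(c2cc(OC)c(OC)c(OC)c2)OC/C1=C\c3cc(OC)c(OC)cc3OC
F3 | step 1 | racemic ethyl 4-[(2,4,5-trimethoxyphenyl)methyl]-2-(3,4,5-trimethoxyphenyl)-2,5-dihydrofuran-3-carboxylate | CCOC(=O)C1=C(Cc2cc(OC)c(OC)cc2OC)COC1c3cc(OC)c(OC)c(OC)c3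
F4 | step 1 | racemic [4-[(2,4,5-trimethoxyphenyl)methyl]-2-(3,4,5-trimethoxyphenyl)-2,5-dihydrofuran-3-yl]methanol | COc1cc(OC)c(OC)cc1CC1=C(CO)C(c2cc(OC)c(OC)c(OC)c2)OC1
F5 | step 1 | [(2R)-4-[(2,4,5-trimethoxyphenyl)methyl]-2-(3,4,5-trimethoxyphenyl)-2,5-dihydrofuran-3-yl]methanol | COc1cc(OC)c(OC)cc1CC1=C(CO)[C@@H](c2cc(OC)c(OC)c(OC)c2)OC1
F6 | step 2 | (2S)-4-[(2,4,5-trimethoxyphenyl)methyl]-2-(3,4,5-trimethoxyphenyl)-2,5-dihydrofuran-3-carboxylic acid | COc1cc(OC)c(OC)cc1CC1=C(C(=O)O)[C@H](c2cc(OC)c(OC)c(OC)c2)OC1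
F7 | step 2 | (2R,3S,4R)-4-[(2,4,5-trimethoxyphenyl)methyl]-2-(3,4,5-trimethoxyphenyl)oxolane-3-carboxylic acid | COc1cc(OC)c(OC)cc1C[C@H]1CO[C@@H](c2cc(OC)c(OC)c(OC)c2)[C@H]1C(=O)O
F8 | step 3 | tert-butyl{[(2S)-4-[(2,4,5-trimethoxyphenyl)methyl]-2-(3,4,5-trimethoxyphenyl)-2,5-dihydrofuran-3-yl]methoxy}dimethylsilane | COc1cc(OC)c(OC)cc1CC1=C(CO[Si](C)(C)C(C)(C)C)[C@H](c2cc(OC)c(OC)c(OC)c2)OC1
F9 | step 3 | tert-butyl{[(2R,3R,4R)-4-[(2,4,5-trimethoxyphenyl)methyl]-2-(3,4,5-trimethoxyphenyl)oxolan-3-yl]methoxy}dimethylsilane | COc1cc(OC)c(OC)cc1C[C@H]1CO[C@@H](c2cc(OC)c(OC)c(OC)c2)[C@H]1CO[Si](C)(C)C(C)(C)C
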